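Start from a one-step world in which Wu simply turns into Ez, then add the other steps one at a time.

    Gu → Dz (k1 = 1.7 × 10⁻⁵ s⁻¹)
    Wu + Dz → Ek + Eb (k2 = 0.0030 M⁻¹ s⁻¹)
    Wu + Ek → Eb + Ek, rate k3*[Ek]*[Wu] (k3 = 0.021 M⁻¹ s⁻¹)
    Wu → Ez (k4 = 1.1 × 10⁻⁵ s⁻¹)

Wu 0.050 M; Gu 2.5 mol%; time 15 d

- why nothing more happens at 15 d, or that something still does (forward and back rates have come level / it is still moving / no working catalyst is left / all of Wu has reacted)
- how much Eb there is at 15 d, in percent of the Wu charged
- how much Ez there is at 15 d, in percent of the Wu charged

- the reaction counts as stopped when no species that holds the Wu changes by six tenths of a point or more over the second half of the time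
- run time (flask): 15 d

With the side step alone, Ez takes every Wu, with a half-life of 0.73 d. The run lasts 20.6 such half-lives, and every step runs one way, so expect all of Wu to have reacted. What remains to find is the split.

Now add growth. Its rate is first order in Wu, with a pseudo-first-order constant k3[Ek], and the side step is first order in Wu too. So at each moment Eb gains on Ez by the ratio k3[Ek]/k4, and [Ek] is the concentration to watch. Put the whole Gu charge of 0.00125 M to work as Ek from the start: the ratio is 2.39, and Eb takes 70.5%.

Next add the release of Dz from Gu: k1 is 1.7 × 10⁻⁵ s⁻¹ and k4 is 1.1 × 10⁻⁵ s⁻¹, a factor of 1.55 between them. Ek starts at zero. By the half-life of Wu under the side step, 65.7% of Gu has reacted. Take half of that as the mean working share, 0.329. Multiply k3 by the mean [Ek] and divide by k4 to get 0.784, the working ratio. Eb then takes 43.9% and Ez 56.1%.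

Last add the step from Dz to Ek. Its half-life at the charged Wu, 0.053 d, is shorter than that of Gu, 0.47 d, so at the start treat the Gu release as the rate-limiting step, and leave the number as it stands.

The forecast says all of Wu has reacted, with Eb 44.3% and Ez 55.7%, and remarks: “The split is therefore kinetic”.

The simulation gives all of Wu has reacted, with Eb 44.4% and Ez 55.6%.

In this flask Eb over Ez reads 0.799, beside the working ratio of 0.784. Now take the neighbour with 0.62 mol% of Gu and keep the same mean share: its working ratio is 0.195, so Eb should take 16.3%. The neighbour ends with Eb 21.3% and Ez 78.7%, a ratio of 0.271.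

All constants stand for no real mixture; the run is a simulation.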